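## Retrosynthetic overview

- **Feature:** ring A is a 1,3,5-trioxygenated benzene (C5–OMe, C7–OH, C8a–O1). Its C8, flanked by the oxygenated carbons C7 and C8a, carries the (R)-configured piperidine carbon C2'.
- **Key disconnection:** ring A is opened by retro-benzannulation into 3-methoxycyclobutenone (C4a, C5, C6, C7) and an (R)-piperidinyl siloxyalkyne (C8, C8a) made from N-Boc-D-pipecolic acid. The bonds are C7–C8, C8a–C4a and C6–C7.
- **Ring C:** disconnected at C4a–C4, C4–C3 and O1–C2 into an o-iodophenol, CO and phenylacetylene (which brings ring B). The desilylated ring A is symmetric, so the iodination needs no regiocontrol.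
- **Order of ring formation:** piperidine (chiral pool), then ring A (benzannulation), then ring C (carbonylative annulation). N-Boc is exchanged for N-Me last, when ring A is deactivated by the pyranone, so that benzylic C2' is never a free amine on a hot, electron-rich ring.

Key step: step 6

Remark on the chemistry: after desilylation ring A is symmetric about the C5···C8 axis (free rotation about C8–C2'), so the flavone locants used for the benzannulation product assume that the silylated oxygen becomes O1; the opposite assignment leads to the same flavone.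

## Route

Step 1
Reactants: 1 N-Boc-D-pipecolic acid, (2R)-1-(tert-butoxycarbonyl)piperidine-2-carboxylic acid
Product: 2 tert-butyl (2R)-2-(hydroxymethyl)piperidine-1-carboxylate
Conditions: BH3·SMe2, THF, 0 °C to rt; MeOH then aqueous work-up
Reagents that add atoms: none
Why: Chemoselective borane reduction of a carboxylic acid through its acyloxyborane leaves the tert-butyl carbamate and the C2 stereocentre untouched.

Step 2
Reactants: 2 tert-butyl (2R)-2-(hydroxymethyl)piperidine-1-carboxylate
Product: 3 tert-butyl (2R)-2-formylpiperidine-1-carboxylate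
Conditions: Dess–Martin periodinane, CH2Cl2, 0 °C to rt; used crude at once
Reagents that add atoms: none
Why: Dess–Martin oxidation stops at the aldehyde under near-neutral conditions that should not enolise the N-Boc α-amino aldehyde.

Step 3
Reactants: 3 tert-butyl (2R)-2-formylpiperidine-1-carboxylate
Product: 4 tert-butyl (2R)-2-ethynylpiperidine-1-carboxylate
Conditions: Ohira–Bestmann reagent, K2CO3, MeOH, 0 °C to rt
Reagents that add atoms: dimethyl (1-diazo-2-oxopropyl)phosphonate, CC(=O)C(=[N+]=[N-])P(=O)(OC)OC
Why: Seyferth–Gilbert homologation in its Ohira–Bestmann form turns the aldehyde into the terminal alkyne with mild carbonate base at low temperature, and C2 takes no part in the hydrogen shift.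

Step 4
Reactants: 4 tert-butyl (2R)-2-ethynylpiperidine-1-carboxylate
Product: 7 tert-butyl (2R)-2-[(triisopropylsilyloxy)ethynyl]piperidine-1-carboxylate, via lithium acetylide 5 (not isolated), via lithium ynolate 6 (not isolated)
Conditions: LiN(SiMe3)2 (2.1 equiv), t-BuOOH, THF, −78 to 0 °C; then i-Pr3SiOTf, −78 to 0 °C; chromatography on Et3N-deactivated silica
Reagents that add atoms: tert-butyl hydroperoxide (used as LiOOt-Bu), CC(C)(C)OO; triisopropylsilyl trifluoromethanesulfonate, CC(C)[Si](OS(=O)(=O)C(F)(F)F)(C(C)C)C(C)C
Why: Oxygen transfer from lithium tert-butyl peroxide to the lithium acetylide gives the ynolate, which the bulky silyl triflate should trap on oxygen and not on carbon (known acetylide-to-ynolate oxidation and O-silylation), with the carbamate and C2 inert at or below 0 °C.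

Step 5
Reactants: 8 3-ethoxycyclobut-2-en-1-one
Product: 9 3-methoxycyclobut-2-en-1-one
Conditions: anhydrous MeOH (solvent), camphorsulfonic acid (cat.), 3 Å molecular sieves, rt; concentrate and repeat; distil
Reagents that add atoms: methanol, CO
Why: Acid-catalysed transetherification of a vinylogous ester by addition of methanol at C3 and loss of ethanol, driven by the excess of methanol; no free 1,3-dione is formed under anhydrous conditions, so the ring should stay closed.

Step 6
Reactants: 7 tert-butyl (2R)-2-[(triisopropylsilyloxy)ethynyl]piperidine-1-carboxylate; 9 3-methoxycyclobut-2-en-1-one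
Product: 14 tert-butyl (2R)-2-[2-hydroxy-4-methoxy-6-(triisopropylsilyloxy)phenyl]piperidine-1-carboxylate, via vinylketene 10 (not isolated), via cyclobutenone adduct 11 (not isolated), via dienylketene 12 (not isolated), via cyclohexadienone 13 (not isolated)
Conditions: 7 and 9 in equimolar amounts; 9 in PhMe added dropwise to 7 in PhMe at 80 °C, then reflux (110 °C), argon, base-washed glassware
Reagents that add atoms: none
Why: Thermal four-electron electrocyclic opening of 9 gives vinylketene 10, whose ketene C=C adds the electron-rich siloxyalkyne 7 in a [2+2] cycloaddition to give the 4-vinylcyclobutenone 11; a second four-electron opening gives dienylketene 12, and tautomerisation of the cyclised dienone 13 gives phenol 14 (Danheiser benzannulation, known for cyclobutenones with triisopropylsiloxyalkynes). Ring A closes by a thermal six-electron electrocyclization of the dienylketene, which forms C6–C7 after C7–C8 and C8a–C4a were made in the cycloaddition. No stereocentre is created: C2' comes from D-pipecolic acid and has no pathway for epimerisation under neutral heating, and the transient ring stereocentre of 11 is erased on ring opening. The step needs one regiochemistry in the ketene–alkyne cycloaddition, and the polarisation of the siloxyalkyne secures it: the carbon β to oxygen, which bears the piperidine, is the nucleophilic end and bonds to the electrophilic ketene carbonyl carbon, so C8 ends between C7–OH and C8a–OSi with the methoxy carbon para to it. Because the 3-methoxy group makes 9 a vinylogous ester that should open more slowly than an alkylcyclobutenone, the partners are combined one to one, with 9 added slowly to the hot alkyne and the temperature raised in stages, so that each portion of vinylketene meets the siloxyalkyne and not a second ketene or the product phenol; the carbamate keeps nitrogen from adding to the ketenes.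

Step 7
Reactants: 14 tert-butyl (2R)-2-[2-hydroxy-4-methoxy-6-(triisopropylsilyloxy)phenyl]piperidine-1-carboxylate
Product: 15 tert-butyl (2R)-2-(2,6-dihydroxy-4-methoxyphenyl)piperidine-1-carboxylate
Conditions: TBAF, AcOH, THF, 0 °C
Reagents that add atoms: none
Why: Fluoride-mediated cleavage of the aryl silyl ether, buffered with acetic acid to protect the electron-rich phenoxide, should give the symmetric resorcinol with the carbamate intact.

Step 8
Reactants: 15 tert-butyl (2R)-2-(2,6-dihydroxy-4-methoxyphenyl)piperidine-1-carboxylate
Product: 16 tert-butyl (2R)-2-(2,6-dihydroxy-3-iodo-4-methoxyphenyl)piperidine-1-carboxylate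
Conditions: NIS (1.0 equiv), CH2Cl2/MeCN, −40 to 0 °C, dark
Reagents that add atoms: N-iodosuccinimide, O=C1CCC(=O)N1I
Why: Electrophilic aromatic iodination of the strongly activated ring; the two open positions, each between an OH and the OMe, are equivalent by rotation about the aryl–C2' bond, so one equivalent at low temperature should give a single mono-iodide.

Step 9
Reactants: 16 tert-butyl (2R)-2-(2,6-dihydroxy-3-iodo-4-methoxyphenyl)piperidine-1-carboxylate; 17 phenylacetylene
Product: 19 tert-butyl (2R)-2-(7-hydroxy-5-methoxy-4-oxo-2-phenyl-4H-chromen-8-yl)piperidine-1-carboxylate, via ynone 18 (not isolated)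
Conditions: PdCl2(dppf) (5 mol %; dppf = 1,1'-bis(diphenylphosphino)ferrocene), CO (20 atm), Et2NH, 100–120 °C
Reagents that add atoms: carbon monoxide, [C-]#[O+]
Why: Palladium-catalysed carbonylative Sonogashira coupling (oxidative addition, CO insertion, alkynylation of the acylpalladium) gives the o-hydroxyaryl ynone, which closes ring C by amine-mediated 6-endo oxa-Michael addition of the ortho oxygen (known carbonylative annulation of o-iodophenols with terminal alkynes); high CO pressure without copper disfavours direct alkyne coupling, the secondary amine favours six- over five-membered closure, and the non-basic carbamate nitrogen keeps C2' fixed.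

Step 10
Reactants: 19 tert-butyl (2R)-2-(7-hydroxy-5-methoxy-4-oxo-2-phenyl-4H-chromen-8-yl)piperidine-1-carboxylate
Product: 21 7-hydroxy-5-methoxy-8-[(2R)-1-methylpiperidin-2-yl]-2-phenyl-4H-chromen-4-one, via secondary amine 20 (not isolated)
Conditions: TFA, CH2Cl2, 0 °C; concentrate; then 37% aq HCHO, NaBH(OAc)3, AcOH, THF, 0 °C to rt
Reagents that add atoms: formaldehyde, C=O
Why: Acidolysis of the Boc group followed by reductive amination with formaldehyde should give the tertiary N-methylamine at or below room temperature; ring A is by now deactivated by the pyranone carbonyl, so the benzylic C8–C2' and C2'–N bonds should not ionise and C2' stays (R).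

## Compound list

1 | N-Boc-D-pipecolic acid, (2R)-1-(tert-butoxycarbonyl)piperidine-2-carboxylic acid | OC(=O)[C@H]1CCCCN1C(=O)OC(C)(C)C | starting material
2 | tert-butyl (2R)-2-(hydroxymethyl)piperidine-1-carboxylate | OC[C@H]1CCCCN1C(=O)OC(C)(C)C | intermediate
3 | tert-butyl (2R)-2-formylpiperidine-1-carboxylate | O=C[C@H]1CCCCN1C(=O)OC(C)(C)C | intermediate
4 | tert-butyl (2R)-2-ethynylpiperidine-1-carboxylate | C#C[C@H]1CCCCN1C(=O)OC(C)(C)C | intermediate
5 | tert-butyl (2R)-2-(lithioethynyl)piperidine-1-carboxylate (lithium acetylide, not isolated) | [Li]C#C[C@H]1CCCCN1C(=O)OC(C)(C)C | intermediate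
6 | lithium 2-[(2R)-1-(tert-butoxycarbonyl)piperidin-2-yl]ethynolate (lithium ynolate, not isolated) | [Li]OC#C[C@H]1CCCCN1C(=O)OC(C)(C)C | intermediate
7 | tert-butyl (2R)-2-[(triisopropylsilyloxy)ethynyl]piperidine-1-carboxylate | CC(C)[Si](OC#C[C@H]1CCCCN1C(=O)OC(C)(C)C)(C(C)C)C(C)C | intermediate
8 | 3-ethoxycyclobut-2-en-1-one | CCOC1=CC(=O)C1 | starting material
9 | 3-methoxycyclobut-2-en-1-one | COC1=CC(=O)C1 | intermediate
10 | 3-methoxybuta-1,3-dien-1-one (vinylketene, not isolated) | COC(=C)C=C=O | intermediate
11 | tert-butyl (2R)-2-[3-(1-methoxyethenyl)-4-oxo-2-(triisopropylsilyloxy)cyclobut-1-en-1-yl]piperidine-1-carboxylate (both epimers at the ring CH, not isolated) | COC(=C)C1C(=O)C([C@H]2CCCCN2C(=O)OC(C)(C)C)=C1O[Si](C(C)C)(C(C)C)C(C)C | intermediate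
12 | tert-butyl (2R)-2-[(3E)-5-methoxy-1-oxo-3-(triisopropylsilyloxy)hexa-1,3,5-trien-2-yl]piperidine-1-carboxylate (dienylketene, not isolated) | O=C=C([C@H]1CCCCN1C(=O)OC(C)(C)C)/C(O[Si](C(C)C)(C(C)C)C(C)C)=C\C(OC)=C | intermediate
13 | tert-butyl (2R)-2-[4-methoxy-6-oxo-2-(triisopropylsilyloxy)cyclohexa-1,3-dien-1-yl]piperidine-1-carboxylate (not isolated) | O=C1CC(OC)=CC(O[Si](C(C)C)(C(C)C)C(C)C)=C1[C@H]2CCCCN2C(=O)OC(C)(C)C | intermediate
14 | tert-butyl (2R)-2-[2-hydroxy-4-methoxy-6-(triisopropylsilyloxy)phenyl]piperidine-1-carboxylate | COc1cc(O)c([C@H]2CCCCN2C(=O)OC(C)(C)C)c(O[Si](C(C)C)(C(C)C)C(C)C)c1 | intermediate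
15 | tert-butyl (2R)-2-(2,6-dihydroxy-4-methoxyphenyl)piperidine-1-carboxylate | COc1cc(O)c([C@H]2CCCCN2C(=O)OC(C)(C)C)c(O)c1 | intermediate
16 | tert-butyl (2R)-2-(2,6-dihydroxy-3-iodo-4-methoxyphenyl)piperidine-1-carboxylate | COc1cc(O)c([C@H]2CCCCN2C(=O)OC(C)(C)C)c(O)c1I | intermediate
17 | phenylacetylene | C#Cc1ccccc1 | starting material
18 | tert-butyl (2R)-2-[2,6-dihydroxy-4-methoxy-3-(3-phenylprop-2-ynoyl)phenyl]piperidine-1-carboxylate (ynone, not isolated) | COc1cc(O)c([C@H]2CCCCN2C(=O)OC(C)(C)C)c(O)c1C(=O)C#Cc1ccccc1 | intermediate
19 | tert-butyl (2R)-2-(7-hydroxy-5-methoxy-4-oxo-2-phenyl-4H-chromen-8-yl)piperidine-1-carboxylate | COc1cc(O)c([C@H]2CCCCN2C(=O)OC(C)(C)C)c2oc(-c3ccccc3)cc(=O)c12 | intermediate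
20 | 7-hydroxy-5-methoxy-2-phenyl-8-[(2R)-piperidin-2-yl]-4H-chromen-4-one (formed as its trifluoroacetate, not isolated) | COc1cc(O)c([C@H]2CCCCN2)c2oc(-c3ccccc3)cc(=O)c12 | intermediate
21 | 7-hydroxy-5-methoxy-8-[(2R)-1-methylpiperidin-2-yl]-2-phenyl-4H-chromen-4-one (CNP0152057.1) | COc1cc(O)c([C@H]2CCCCN2C)c2oc(-c3ccccc3)cc(=O)c12 | target

## Step count and risks

Total step count: 10 (steps 1–10, of which step 5 prepares the cyclobutenone).
Longest linear sequence: 9 steps (1 to 21 through steps 1–4 and 6–10).

Three steps most likely to fail: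

1. **Step 6.** The vinylogous-ester cyclobutenone may open to the vinylketene only at temperatures at which the siloxyalkyne is lost by thermal rearrangement or the ketene oligomerises, and the phenol formed may be acylated by vinylketene, which would leave part of the alkyne unconsumed. The fallback makes the same vinylketene at room temperature by a photochemical Wolff rearrangement instead of a thermal ring opening. Commercial 3,3-dimethoxybutan-2-one is heated with catalytic TsOH while methanol distils, to give 3-methoxybut-3-en-2-one F1. Its lithium enolate (LiN(SiMe3)2, THF, −78 °C) is trifluoroacetylated with 2,2,2-trifluoroethyl trifluoroacetate to 1,1,1-trifluoro-5-methoxyhex-5-ene-2,4-dione F2. Detrifluoroacetylative diazo transfer (MsN3, Et3N, H2O, MeCN) then gives 1-diazo-3-methoxybut-3-en-2-one F3. Irradiation of F3 with 7 in CH2Cl2 at rt should generate 10 and from it 11, and brief warming to 80 °C should complete the sequence. The fallback sets out from 7 and comes back to the route at 10, hence at 14.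

2. **Step 9.** Coupling may occur without CO insertion (leading to a 2-phenylbenzofuran), the ynone may close to the five-membered aurone, the iodide may be lost by protodeiodination, or oxidative addition may be slow at the iodide between two ortho substituents. The fallback builds ring C by enolate acylation and cyclodehydration with the Boc group kept. Stille coupling of 16 with tributyl(1-ethoxyvinyl)stannane (Pd(PPh3)4, CuI, dioxane, 90 °C) should give tert-butyl (2R)-2-[3-(1-ethoxyethenyl)-2,6-dihydroxy-4-methoxyphenyl]piperidine-1-carboxylate F4. Hydrolysis with 1 M HCl in THF at rt gives tert-butyl (2R)-2-(3-acetyl-2,6-dihydroxy-4-methoxyphenyl)piperidine-1-carboxylate F5. Its trianion (LiN(SiMe3)2, 4 equiv, THF, −78 °C) is C-benzoylated with one equivalent of benzoyl chloride (Baker–Venkataraman-type diketone synthesis) to tert-butyl (2R)-2-[2,6-dihydroxy-4-methoxy-3-(3-oxo-3-phenylpropanoyl)phenyl]piperidine-1-carboxylate F6. TFA at 0 °C to rt should then cyclodehydrate the diketone and remove the Boc group in one operation. The fallback sets out from 16 and comes back at 20, which is N-methylated as in the second half of step 10.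

3. **Step 4.** Oxygen transfer to the acetylide may be incomplete, peroxide or amide base may attack the carbamate, or the siloxyalkyne may hydrolyse on silica. The fallback reaches the ynolate by a Kowalski ester homologation instead of acetylide oxidation. Acid 1 is esterified (MeI, K2CO3, DMF) to 1-tert-butyl 2-methyl (2R)-piperidine-1,2-dicarboxylate F7. Addition of LiCHBr2 (CH2Br2, lithium 2,2,6,6-tetramethylpiperidide, THF, −78 °C) and then LiN(SiMe3)2 gives the lithium enolate of tert-butyl (2R)-2-(2,2-dibromoacetyl)piperidine-1-carboxylate F8. Bromine–lithium exchange with n-BuLi and warming to 0 °C induces the 1,2-shift of the piperidinyl carbon with retention to ynolate 6, which is silylated with i-Pr3SiOTf as in step 4. The fallback sets out from 1 and comes back at 6, hence at 7.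

## Further compounds

F1 | step 6 | 3-methoxybut-3-en-2-one | COC(=C)C(C)=O
F2 | step 6 | 1,1,1-trifluoro-5-methoxyhex-5-ene-2,4-dione | COC(=C)C(=O)CC(=O)C(F)(F)F
F3 | step 6 | 1-diazo-3-methoxybut-3-en-2-one | COC(=C)C(=O)C=[N+]=[N-]
F4 | step 9 | tert-butyl (2R)-2-[3-(1-ethoxyethenyl)-2,6-dihydroxy-4-methoxyphenyl]piperidine-1-carboxylate | CCOC(=C)c1c(OC)cc(O)c([C@H]2CCCCN2C(=O)OC(C)(C)C)c1O
F5 | step 9 | tert-butyl (2R)-2-(3-acetyl-2,6-dihydroxy-4-methoxyphenyl)piperidine-1-carboxylate | CC(=O)c1c(OC)cc(O)c([C@H]2CCCCN2C(=O)OC(C)(C)C)c1O
F6 | step 9 | tert-butyl (2R)-2-[2,6-dihydroxy-4-methoxy-3-(3-oxo-3-phenylpropanoyl)phenyl]piperidine-1-carboxylate | O=C(CC(=O)c1c(OC)cc(O)c([C@H]2CCCCN2C(=O)OC(C)(C)C)c1O)c1ccccc1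
F7 | step 4 | 1-tert-butyl 2-methyl (2R)-piperidine-1,2-dicarboxylate | COC(=O)[C@H]1CCCCN1C(=O)OC(C)(C)C
F8 | step 4 | tert-butyl (2R)-2-(2,2-dibromoacetyl)piperidine-1-carboxylate | BrC(Br)C(=O)[C@H]1CCCCN1C(=O)OC(C)(C)C
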